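## Retrosynthetic overview

1. Target ⇐ global Lewis-acid deprotection (three aryl OMe, one CO2Bn) of the fully protected 8-aryloxy-6-methoxy-3-pentylisocoumarin.
2. Pyranone ring ⇐ acid-catalysed enol-lactonisation of a methyl 2-(2-oxoheptyl)benzoate. Its ArCH2–C(=O) bond (C4–C3 of the isocoumarin) ⇐ intermolecular crossed Claisen-type condensation of the lithiated ring A toluate with the Weinreb amide of hexanoic acid; this key C–C bond joins the diaryl ether fragment to the C6 chain.
3. Diaryl ether C–O bond ⇐ Ullmann coupling of methyl 2-bromo-4-methoxy-6-methylbenzoate (ring A) with benzyl 3-hydroxy-4,6-dimethoxy-2-pentylbenzoate (ring B).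
4. Ring A bromide ⇐ 4-methoxy-2-methylaniline (bromination, iodo-dediazoniation, iodine–magnesium exchange and methoxycarbonylation). Ring B phenol ⇐ olivetol via its symmetrical dibromo dimethyl ether, desymmetrised by two successive bromine–lithium exchanges (first to OH, then to CO2Bn).
5. Ring order: both benzene rings are bought intact; the only ring built is the pyranone ring of the isocoumarin, in the penultimate step.

Assumption: the target SMILES has no stereocentre and no stereogenic double bond, so the compound is achiral and the route delivers the one structure shown.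

## Route

Step 1
Reactants: 1 4-methoxy-2-methylaniline
Product: 2 2-bromo-4-methoxy-6-methylaniline
Conditions: NBS (1.0 equiv), MeCN, −10 to 0 °C
Reagents that add atoms: N-bromosuccinimide, O=C1CCC(=O)N1Br
Why: Electrophilic aromatic bromination in which the free amino group is the dominant ortho/para director and, with its para position (OMe) and one ortho position (CH3) blocked, bromine enters the single open ortho position.

Step 2
Reactants: 2 2-bromo-4-methoxy-6-methylaniline
Product: 4 1-bromo-2-iodo-5-methoxy-3-methylbenzene, via arenediazonium chloride 3 (not isolated)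
Conditions: NaNO2, aq. HCl, MeCN–H2O, 0 °C; then KI, 0 °C → rt
Reagents that add atoms: potassium iodide, [K+].[I-]
Why: Diazotisation followed by Sandmeyer-type iodo-dediazoniation replaces NH2 by iodine at the same carbon, so the substitution pattern is fixed without regiochemical ambiguity.

Step 3
Reactants: 4 1-bromo-2-iodo-5-methoxy-3-methylbenzene
Product: 6 methyl 2-bromo-4-methoxy-6-methylbenzoate, via arylmagnesium chloride 5 (not isolated)
Conditions: iPrMgCl·LiCl (1.1 equiv), THF, −30 °C, 1 h; then ClCO2Me (2 equiv), −30 → 0 °C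
Reagents that add atoms: methyl chloroformate, COC(=O)Cl
Why: Halogen–magnesium exchange is much faster at C–I than at C–Br, the ortho-bromoaryl Grignard reagent is stable below 0 °C, and its acylation by the chloroformate stops at the di-ortho-substituted ester.

Step 4
Reactants: 7 olivetol (5-pentylbenzene-1,3-diol)
Product: 8 1,3-dimethoxy-5-pentylbenzene
Conditions: MeI (2.5 equiv), K2CO3 (3 equiv), acetone, reflux
Reagents that add atoms: iodomethane, CI
Why: Williamson ether synthesis methylates both phenols cleanly.

Step 5
Reactants: 8 1,3-dimethoxy-5-pentylbenzene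
Product: 9 2,4-dibromo-1,5-dimethoxy-3-pentylbenzene
Conditions: NBS (2.1 equiv), MeCN, 0 °C → rt, dark
Reagents that add atoms: N-bromosuccinimide, O=C1CCC(=O)N1Br
Why: Electrophilic aromatic bromination of a 1,3-dimethoxyarene goes twice to the positions ortho to one and para to the other methoxy group (both flanking the pentyl chain) and not between the two methoxy groups, giving the symmetrical dibromide.

Step 6
Reactants: 9 2,4-dibromo-1,5-dimethoxy-3-pentylbenzene
Product: 12 3-bromo-4,6-dimethoxy-2-pentylphenol, via monolithiated arene 10 (not isolated), via lithium aryltrimethoxyborate 11 (not isolated)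
Conditions: n-BuLi (1.05 equiv), THF, −78 °C; B(OMe)3, −78 °C → rt; then AcOH, 30% H2O2, 0 °C → rt
Reagents that add atoms: hydrogen peroxide, OO
Why: Bromine–lithium exchange on the symmetrical dibromide can give only one monolithio species, and borylation followed by peroxide oxidation (1,2-aryl shift from boron to oxygen) turns exactly that carbon into the phenol.

Step 7
Reactants: 12 3-bromo-4,6-dimethoxy-2-pentylphenol
Product: 13 2-bromo-1,5-dimethoxy-4-(methoxymethoxy)-3-pentylbenzene
Conditions: MOMCl (2 equiv), iPr2NEt (3 equiv), CH2Cl2, 0 → 40 °C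
Reagents that add atoms: chloromethyl methyl ether, COCCl
Why: O-alkylation of the phenol gives an acetal ether that survives the next organolithium step and is later removed by mild acid without touching a benzyl ester.

Step 8
Reactants: 13 2-bromo-1,5-dimethoxy-4-(methoxymethoxy)-3-pentylbenzene
Product: 15 benzyl 4,6-dimethoxy-3-(methoxymethoxy)-2-pentylbenzoate, via aryllithium 14 (not isolated)
Conditions: n-BuLi (1.1 equiv), THF, −78 °C; then cannulated into ClCO2Bn (2 equiv), THF, −78 → 0 °C
Reagents that add atoms: benzyl chloroformate, O=C(Cl)OCc1ccccc1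
Why: The second bromine–lithium exchange followed by acylation of the aryllithium with the chloroformate places the carboxyl carbon exactly at the former C–Br position, and the di-ortho-substituted ester is too hindered for a second addition.

Step 9
Reactants: 15 benzyl 4,6-dimethoxy-3-(methoxymethoxy)-2-pentylbenzoate
Product: 16 benzyl 3-hydroxy-4,6-dimethoxy-2-pentylbenzoate
Conditions: conc. HCl (cat.), MeOH–THF, 50 °C
Reagents that add atoms: none
Why: Acid-catalysed acetal exchange (MOM cleavage) frees the phenol while the methyl ethers and the hindered benzyl ester are inert.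

Step 10
Reactants: 17 hexanoyl chloride; 18 N,O-dimethylhydroxylamine hydrochloride
Product: 19 N-methoxy-N-methylhexanamide
Conditions: K2CO3 (2.5 equiv), H2O–CH2Cl2, 0 °C → rt
Reagents that add atoms: none
Why: Schotten–Baumann N-acylation of the hydroxylamine by the acid chloride gives the Weinreb amide.

Step 11
Reactants: 6 methyl 2-bromo-4-methoxy-6-methylbenzoate; 16 benzyl 3-hydroxy-4,6-dimethoxy-2-pentylbenzoate
Product: 20 benzyl 4,6-dimethoxy-3-[5-methoxy-2-(methoxycarbonyl)-3-methylphenoxy]-2-pentylbenzoate
Conditions: CuI (20 mol%), N,N-dimethylglycine (40 mol%), Cs2CO3 (2 equiv), 1,4-dioxane, 105 °C, Ar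
Reagents that add atoms: none
Why: Ullmann-type copper-catalysed C–O coupling in which the aryl bromide is activated by its ortho ester and the electron-rich phenoxide of 16 is the only nucleophile, so the hindered diaryl ether forms without touching either ester.

Step 12
Reactants: 20 benzyl 4,6-dimethoxy-3-[5-methoxy-2-(methoxycarbonyl)-3-methylphenoxy]-2-pentylbenzoate; 19 N-methoxy-N-methylhexanamide
Product: 23 benzyl 4,6-dimethoxy-3-[5-methoxy-2-(methoxycarbonyl)-3-(2-oxoheptyl)phenoxy]-2-pentylbenzoate, via benzylic lithium species 21 (not isolated), via lithium hemiaminal alkoxide 22 (not isolated)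
Conditions: LiN(iPr)2 (1.3 equiv), THF, −78 °C, 30 min; then 19 (1.5 equiv), −78 → −40 °C; cold 1 M HCl quench
Reagents that add atoms: none
Why: LiN(iPr)2 deprotonates the ortho-methyl group of the ring A toluate (lateral lithiation; the secondary, doubly flanked benzylic CH2 of ring B is far slower) to a vinylogous ester enolate, and its intermolecular crossed Claisen-type condensation with the Weinreb amide stops at the chelated tetrahedral adduct, so the ketone appears only on work-up and neither over-addition nor proton quench occurs.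

Step 13
Reactants: 23 benzyl 4,6-dimethoxy-3-[5-methoxy-2-(methoxycarbonyl)-3-(2-oxoheptyl)phenoxy]-2-pentylbenzoate
Product: 24 benzyl 4,6-dimethoxy-3-[(6-methoxy-1-oxo-3-pentyl-1H-isochromen-8-yl)oxy]-2-pentylbenzoate
Conditions: TsOH·H2O (20 mol%), toluene, reflux, 4 Å MS
Reagents that add atoms: none
Why: Acid-catalysed enol-lactonisation (intramolecular transesterification by the ketone enol) closes the six-membered pyranone with loss of methanol, and the new C3=C4 bond is endocyclic so no alkene geometry arises.

Step 14
Reactants: 24 benzyl 4,6-dimethoxy-3-[(6-methoxy-1-oxo-3-pentyl-1H-isochromen-8-yl)oxy]-2-pentylbenzoate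
Product: 25 4,6-dihydroxy-3-[(6-hydroxy-1-oxo-3-pentyl-1H-isochromen-8-yl)oxy]-2-pentylbenzoic acid (CNP0439913.0)
Conditions: BBr3 (10 equiv), CH2Cl2, −78 °C → rt, 16 h; then ice-water
Reagents that add atoms: none
Why: Lewis-acid ether and ester cleavage in which BBr3 removes the three aryl methyl groups and the benzyl group by bromide attack at the alkyl carbon, while the diaryl ether and the enol lactone are stable and the resorcylic acid is released only on cold aqueous work-up.

## Compound list

1 | 4-methoxy-2-methylaniline | COc1ccc(N)c(C)c1 | starting material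
2 | 2-bromo-4-methoxy-6-methylaniline | COc1cc(C)c(N)c(Br)c1 | intermediate
3 | 2-bromo-4-methoxy-6-methylbenzenediazonium chloride (formed in the flask) | COc1cc(C)c([N+]#N)c(Br)c1.[Cl-] | intermediate
4 | 1-bromo-2-iodo-5-methoxy-3-methylbenzene | COc1cc(C)c(I)c(Br)c1 | intermediate
5 | (2-bromo-4-methoxy-6-methylphenyl)magnesium chloride (formed in the flask) | COc1cc(C)c([Mg]Cl)c(Br)c1 | intermediate
6 | methyl 2-bromo-4-methoxy-6-methylbenzoate | COC(=O)c1c(C)cc(OC)cc1Br | intermediate
7 | olivetol (5-pentylbenzene-1,3-diol) | CCCCCc1cc(O)cc(O)c1 | starting material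
8 | 1,3-dimethoxy-5-pentylbenzene | CCCCCc1cc(OC)cc(OC)c1 | intermediate
9 | 2,4-dibromo-1,5-dimethoxy-3-pentylbenzene | CCCCCc1c(Br)c(OC)cc(OC)c1Br | intermediate
10 | (3-bromo-4,6-dimethoxy-2-pentylphenyl)lithium (formed in the flask) | CCCCCc1c([Li])c(OC)cc(OC)c1Br | intermediate
11 | lithium (3-bromo-4,6-dimethoxy-2-pentylphenyl)trimethoxyborate (formed in the flask) | CCCCCc1c([B-](OC)(OC)OC)c(OC)cc(OC)c1Br.[Li+] | intermediate
12 | 3-bromo-4,6-dimethoxy-2-pentylphenol | CCCCCc1c(O)c(OC)cc(OC)c1Br | intermediate
13 | 2-bromo-1,5-dimethoxy-4-(methoxymethoxy)-3-pentylbenzene | CCCCCc1c(OCOC)c(OC)cc(OC)c1Br | intermediate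
14 | [4,6-dimethoxy-3-(methoxymethoxy)-2-pentylphenyl]lithium (formed in the flask) | CCCCCc1c(OCOC)c(OC)cc(OC)c1[Li] | intermediate
15 | benzyl 4,6-dimethoxy-3-(methoxymethoxy)-2-pentylbenzoate | CCCCCc1c(OCOC)c(OC)cc(OC)c1C(=O)OCc1ccccc1 | intermediate
16 | benzyl 3-hydroxy-4,6-dimethoxy-2-pentylbenzoate | CCCCCc1c(O)c(OC)cc(OC)c1C(=O)OCc1ccccc1 | intermediate
17 | hexanoyl chloride | CCCCCC(=O)Cl | starting material
18 | N,O-dimethylhydroxylamine hydrochloride | CNOC.Cl | starting material
19 | N-methoxy-N-methylhexanamide | CCCCCC(=O)N(C)OC | intermediate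
20 | benzyl 4,6-dimethoxy-3-[5-methoxy-2-(methoxycarbonyl)-3-methylphenoxy]-2-pentylbenzoate | COC(=O)c1c(C)cc(OC)cc1Oc1c(OC)cc(OC)c(C(=O)OCc2ccccc2)c1CCCCC | intermediate
21 | benzylic lithium species of 20, lithiated at the ring A methyl group (formed in the flask) | COC(=O)c1c(C[Li])cc(OC)cc1Oc1c(OC)cc(OC)c(C(=O)OCc2ccccc2)c1CCCCC | intermediate
22 | lithium hemiaminal alkoxide from 21 and 19 (formed in the flask; racemic at the transient hemiaminal carbon, which is lost on work-up) | CCCCCC(O[Li])(N(C)OC)Cc1cc(OC)cc(Oc2c(OC)cc(OC)c(C(=O)OCc3ccccc3)c2CCCCC)c1C(=O)OC | intermediate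
23 | benzyl 4,6-dimethoxy-3-[5-methoxy-2-(methoxycarbonyl)-3-(2-oxoheptyl)phenoxy]-2-pentylbenzoate | CCCCCC(=O)Cc1cc(OC)cc(Oc2c(OC)cc(OC)c(C(=O)OCc3ccccc3)c2CCCCC)c1C(=O)OC | intermediate
24 | benzyl 4,6-dimethoxy-3-[(6-methoxy-1-oxo-3-pentyl-1H-isochromen-8-yl)oxy]-2-pentylbenzoate | CCCCCc1cc2cc(OC)cc(Oc3c(OC)cc(OC)c(C(=O)OCc4ccccc4)c3CCCCC)c2c(=O)o1 | intermediate
25 | 4,6-dihydroxy-3-[(6-hydroxy-1-oxo-3-pentyl-1H-isochromen-8-yl)oxy]-2-pentylbenzoic acid (CNP0439913.0, achiral) | CCCCCc1cc2cc(O)cc(Oc3c(O)cc(O)c(C(=O)O)c3CCCCC)c2c(=O)o1 | target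

## Summary

Total step count: 14.
Longest linear sequence: 10 steps (olivetol 7 → 25 through steps 4–9 and 11–14).

Steps most likely to fail:

Step 11 (Ullmann coupling). The ether is tri-ortho-substituted, so the coupling may be slow and 6 may be lost by protodebromination. The fallback sets out from 6 and comes back to the route at 20. Borylation of 6 with B2pin2 (PdCl2(dppf), KOAc, dioxane, 90 °C) gives the pinacol boronate methyl 4-methoxy-2-methyl-6-(4,4,5,5-tetramethyl-1,3,2-dioxaborolan-2-yl)benzoate F1. Cleavage of the pinacol ester with NaIO4 and NH4OAc in acetone–water gives [5-methoxy-2-(methoxycarbonyl)-3-methylphenyl]boronic acid F2. Chan–Lam–Evans coupling of F2 with phenol 16 (Cu(OAc)2, pyridine, 4 Å MS, air, CH2Cl2, rt) then gives 20. The C–O bond is thus made from an aryl nucleophile at room temperature instead of from an aryl halide at 105 °C.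

Step 12 (lateral lithiation and Claisen-type acylation). Compound 20 carries a second benzylic position next to an ester (the pentyl CH2 of ring B) and two esters, so the anion may form unselectively or incompletely. The fallback sets out from 6 and comes back to the route at 24. The same acylation is run before the ether coupling, on the simple bromotoluate 6, which has only one benzylic site and one ester. LiN(iPr)2 in THF at −78 °C followed by 19 gives methyl 2-bromo-4-methoxy-6-(2-oxoheptyl)benzoate F3. TsOH in refluxing toluene closes it to 8-bromo-6-methoxy-3-pentyl-1H-isochromen-1-one F4. Coupling of F4 with phenol 16 (CuI, N,N-dimethylglycine, Cs2CO3, dioxane, 105 °C) gives 24 directly.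

Step 14 (global BBr3 deprotection). The 6-OMe group of the isocoumarin cleaves slowly, benzyl bromide can C-benzylate the electron-rich rings, and the 2,4-dihydroxybenzoic acid can decarboxylate if warmed in acid. The fallback sets out from 24 and comes back to the route at 25. The benzyl ester is removed first by hydrogenolysis (H2 1 atm, 10% Pd/C, EtOAc, rt, stopped at full conversion so that the C3=C4 bond is kept), giving 4,6-dimethoxy-3-[(6-methoxy-1-oxo-3-pentyl-1H-isochromen-8-yl)oxy]-2-pentylbenzoic acid F5. The three methyl ethers of F5 are then cleaved with BCl3 and n-Bu4NI (CH2Cl2, −78 °C → rt), which works by iodide attack and generates no benzyl electrophile, giving 25.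

Further compounds
F1 | step 11 | methyl 4-methoxy-2-methyl-6-(4,4,5,5-tetramethyl-1,3,2-dioxaborolan-2-yl)benzoate | COC(=O)c1c(C)cc(OC)cc1B1OC(C)(C)C(C)(C)O1
F2 | step 11 | [5-methoxy-2-(methoxycarbonyl)-3-methylphenyl]boronic acid | COC(=O)c1c(C)cc(OC)cc1B(O)O
F3 | step 12 | methyl 2-bromo-4-methoxy-6-(2-oxoheptyl)benzoate | CCCCCC(=O)Cc1cc(OC)cc(Br)c1C(=O)OC
F4 | step 12 | 8-bromo-6-methoxy-3-pentyl-1H-isochromen-1-one | CCCCCc1cc2cc(OC)cc(Br)c2c(=O)o1
F5 | step 14 | 4,6-dimethoxy-3-[(6-methoxy-1-oxo-3-pentyl-1H-isochromen-8-yl)oxy]-2-pentylbenzoic acid | CCCCCc1cc2cc(OC)cc(Oc3c(OC)cc(OC)c(C(=O)O)c3CCCCC)c2c(=O)o1
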